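Ring A is made last. Its oxygenated carbons C5 and C8 are each attached to a fusion carbon of ring B (C4a, C8a), and they differ only in that the C5 oxygen is methylated and the C8 oxygen is free. A phthalide annulated at C4a–C8a encodes exactly this: its C=O carbon becomes C5 and its CH2 becomes C8. The derived ortho ester, carrying the silyl-protected S side chain at the future C2, is opened to a 1-methoxyisobenzofuran that takes up phenyl vinyl sulfoxide as an acetylene equivalent, so that one operation forms C5–C6 and C7–C8, closes ring A and sets the OMe/OH pattern. The stereocentre is introduced only after the lithiation steps.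

Key step: step 9

Remark: locants C1–C8a follow the naphthoquinone numbering of the target (carbonyls C1 and C4, side chain on C2, carbinol carbon C1'); the carbinol centre is S in every chiral compound, because the ring carbon outranks the CH2 group throughout.
Assumption: salt-free (−)-Ipc2B(allyl), derived from (+)-α-pinene, is bought as a solution; organometallic steps are run under argon.

Step 1
Reactants: 1 4-bromo-2,5-dimethoxybenzaldehyde
Product: 2 2-(4-bromo-2,5-dimethoxyphenyl)-1,3-dioxolane
Conditions: HOCH2CH2OH (3 equiv), p-TsOH·H2O (2 mol %), toluene, reflux, Dean–Stark trap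
Reagents that add atoms: ethane-1,2-diol, OCCO
Why: Acid-catalysed acetalisation with azeotropic removal of water masks the aldehyde as a 1,3-dioxolane that is stable to the two organolithium steps.

Step 2
Reactants: 2 2-(4-bromo-2,5-dimethoxyphenyl)-1,3-dioxolane; 3 N,N-diethylcarbamoyl chloride
Product: 5 4-(1,3-dioxolan-2-yl)-N,N-diethyl-2,5-dimethoxybenzamide, via aryllithium 4 (not isolated)
Conditions: n-BuLi (1.05 equiv), THF, −78 °C; then 3, −78 °C → rt
Reagents that add atoms: none
Why: Bromine–lithium exchange on the aryl bromide is fast at −78 °C and leaves the acetal untouched, and the aryllithium is then acylated by the carbamoyl chloride to give the tertiary benzamide that will serve as the directing group.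

Step 3
Reactants: 5 4-(1,3-dioxolan-2-yl)-N,N-diethyl-2,5-dimethoxybenzamide
Product: 7 4-(1,3-dioxolan-2-yl)-N,N-diethyl-2-formyl-3,6-dimethoxybenzamide, via ortho-lithiated amide 6 (not isolated)
Conditions: s-BuLi (1.2 equiv), TMEDA (1.2 equiv), THF, −78 °C; then DMF, −78 °C → 0 °C; aq. NH4Cl
Reagents that add atoms: N,N-dimethylformamide, CN(C)C=O
Why: Directed ortho-metalation: the diethylamide and the ring methoxy group on either side of the same C–H act together, so that s-BuLi/TMEDA removes only the proton between them and DMF formylates the resulting aryllithium, which fixes the orientation of the later lactone.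

Step 4
Reactants: 7 4-(1,3-dioxolan-2-yl)-N,N-diethyl-2-formyl-3,6-dimethoxybenzamide
Product: 9 4,7-dimethoxy-1-oxo-1,3-dihydroisobenzofuran-5-carbaldehyde, via hydroxymethyl amide 8 (not isolated)
Conditions: NaBH4, MeOH, 0 °C; acetone quench; then 6 M HCl, THF, 60 °C
Reagents that add atoms: water, O
Why: Borohydride reduces the aldehyde only, and in warm aqueous acid the new benzylic hydroxyl displaces diethylamine from the neighbouring twisted amide (acid-mediated lactonisation to the phthalide) while the dioxolane is hydrolysed to the free aldehyde.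

Step 5
Reactants: 9 4,7-dimethoxy-1-oxo-1,3-dihydroisobenzofuran-5-carbaldehyde
Product: 10 5-[(S)-1-hydroxybut-3-enyl]-4,7-dimethoxyisobenzofuran-1(3H)-one
Conditions: (−)-Ipc2B(allyl) (1.3 equiv), Et2O/THF, −78 °C; then NaBO3·4H2O, THF/H2O, rt
Reagents that add atoms: (−)-B-allyldiisopinocampheylborane, C=CCB([C@@H]1C[C@@H]2C[C@H]([C@H]1C)C2(C)C)[C@@H]1C[C@@H]2C[C@H]([C@H]1C)C2(C)C
Why: Asymmetric allylboration (Brown allylation) through a closed chair transition state in which the isopinocampheyl groups derived from (+)-α-pinene deliver the allyl group to the aldehyde face that leads to the S carbinol (reagent control), the lactone being inert to the allylborane at −78 °C.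

Step 6
Reactants: 10 5-[(S)-1-hydroxybut-3-enyl]-4,7-dimethoxyisobenzofuran-1(3H)-one
Product: 11 5-[(S)-1-(tert-butyldimethylsilyloxy)but-3-enyl]-4,7-dimethoxyisobenzofuran-1(3H)-one
Conditions: TBSCl, imidazole, DMF, rt
Reagents that add atoms: tert-butyldimethylsilyl chloride, C[Si](C)(Cl)C(C)(C)C
Why: Silylation of the secondary alcohol by the silyl chloride under imidazole catalysis protects the carbinol for the cationic, thermal and oxidative steps that follow without touching the stereocentre.

Step 7
Reactants: 11 5-[(S)-1-(tert-butyldimethylsilyloxy)but-3-enyl]-4,7-dimethoxyisobenzofuran-1(3H)-one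
Product: 12 5-[(S)-1-(tert-butyldimethylsilyloxy)-4-methylpent-3-enyl]-4,7-dimethoxyisobenzofuran-1(3H)-one
Conditions: 2-methylbut-2-ene (co-solvent, large excess), second-generation Grubbs catalyst (H2IMes)(PCy3)Cl2Ru=CHPh (3 mol %), CH2Cl2, 40 °C, sealed vessel
Reagents that add atoms: 2-methylbut-2-ene, CC=C(C)C
Why: Olefin cross-metathesis of the terminal alkene against an excess of 2-methylbut-2-ene installs the trisubstituted dimethyl-substituted alkene, is driven by loss of propene and raises no E/Z question.

Step 8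
Reactants: 12 5-[(S)-1-(tert-butyldimethylsilyloxy)-4-methylpent-3-enyl]-4,7-dimethoxyisobenzofuran-1(3H)-one
Product: 14 1,1,4,7-tetramethoxy-5-[(S)-1-(tert-butyldimethylsilyloxy)-4-methylpent-3-enyl]-1,3-dihydroisobenzofuran, via O-methyl lactonium tetrafluoroborate 13 (not isolated)
Conditions: Me3OBF4 (3 equiv), 2,6-di-tert-butyl-4-methylpyridine (0.5 equiv), CH2Cl2, rt; then NaOMe (excess), MeOH, −78 °C → 0 °C; isolation over basic alumina
Reagents that add atoms: trimethyloxonium tetrafluoroborate, C[O+](C)C.F[B-](F)(F)F; sodium methoxide, [Na+].[O-]C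
Why: O-Methylation of the lactone carbonyl by the oxonium salt (Meerwein alkylation) gives a dialkoxycarbenium ion that methoxide captures at carbon under kinetic control to form the cyclic ortho ester, while the hindered pyridine buffers adventitious acid so that the silyl ether and the alkene should survive.

Step 9
Reactants: 14 1,1,4,7-tetramethoxy-5-[(S)-1-(tert-butyldimethylsilyloxy)-4-methylpent-3-enyl]-1,3-dihydroisobenzofuran; 15 phenyl vinyl sulfoxide
Product: 19 7-[(S)-1-(tert-butyldimethylsilyloxy)-4-methylpent-3-enyl]-4,5,8-trimethoxynaphthalen-1-ol, via 1-methoxyisobenzofuran 16 (not isolated), via sulfinyl oxa-bridged cycloadduct 17 (not isolated), via 1-methoxy-1,4-epoxynaphthalene 18 (not isolated)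
Conditions: 15 (3 equiv), pivalic acid (2 mol %), toluene, 110 °C, sealed tube, argon
Reagents that add atoms: none
Why: Pivalic acid protonates one methoxy group of ortho ester 14, methanol leaves, and the resulting cyclic dialkoxycarbenium ion sheds its C3 proton to give isobenzofuran 16, an o-quinoid diene that combines with the electron-poor alkene of 15 at C1 and C3 to furnish the oxa-bridged ketal 17; at 110 °C the sulfoxide of 17 departs as PhSOH through a five-centre syn elimination, and the bridgehead C–O bond of the resulting 18 then heterolyses on the methoxy-substituted side, the other bridgehead giving up its proton so that naphthol 19 is formed. Both halves have close analogies, namely the conversion of phthalide ortho esters into 1-alkoxyisobenzofurans that are intercepted by dienophiles and end as 4-alkoxy-1-naphthols, and the Diels–Alder use of phenyl vinyl sulfoxide as a surrogate for acetylene. Ring A is closed by an intermolecular [4+2] cycloaddition (diene carbons C1/C3 of the furan, two C–C bonds made in a single event), so that no ring-closure preference has to be overcome. No stereocentre is created, because every sp3 carbon formed in 17 and 18 becomes sp2 in 19 and the S carbinol lies outside the reacting system. What the step needs is chemoselectivity in the aromatisation, with PhSOH lost and the bridge oxygen kept as the C8 hydroxyl, and this is secured by the bridgehead methoxy group, which makes its own carbon the site of ionisation, and by an acid that is weak and present only in trace; the regiochemistry of the cycloaddition is irrelevant since sulfur is excised, and the OMe/OH assignment was already fixed by the direction of the lactone built in steps 3 and 4.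

Step 10
Reactants: 19 7-[(S)-1-(tert-butyldimethylsilyloxy)-4-methylpent-3-enyl]-4,5,8-trimethoxynaphthalen-1-ol
Product: 20 7-[(S)-1-(tert-butyldimethylsilyloxy)-4-methylpent-3-enyl]-4,5,8-trimethoxynaphthalen-1-yl acetate
Conditions: Ac2O, pyridine, DMAP (cat.), CH2Cl2, 0 °C → rt
Reagents that add atoms: acetic anhydride, CC(=O)OC(C)=O
Why: DMAP-catalysed O-acetylation converts the electron-rich free naphthol of ring A into an aryl acetate, which lowers the oxidisability of ring A below that of the dimethoxy ring B before the oxidation.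

Step 11
Reactants: 20 7-[(S)-1-(tert-butyldimethylsilyloxy)-4-methylpent-3-enyl]-4,5,8-trimethoxynaphthalen-1-yl acetate
Product: 21 7-[(S)-1-(tert-butyldimethylsilyloxy)-4-methylpent-3-enyl]-4-methoxy-5,8-dioxo-5,8-dihydronaphthalen-1-yl acetate
Conditions: (NH4)2Ce(NO3)6 (2.5 equiv), MeCN/H2O 2:1, 0 °C
Reagents that add atoms: water, O
Why: Oxidative demethylation with tetravalent cerium: electron transfer occurs from the more electron-rich 1,4-dimethoxy ring B, water attacks the two methoxy-bearing carbons and methanol is expelled to give the quinone, whereas ring A carries a single ether and a deactivating acetoxy group and cannot reach a quinone without losing its acyl group.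

Step 12
Reactants: 21 7-[(S)-1-(tert-butyldimethylsilyloxy)-4-methylpent-3-enyl]-4-methoxy-5,8-dioxo-5,8-dihydronaphthalen-1-yl acetate
Product: 23 8-hydroxy-2-[(S)-1-hydroxy-4-methylpent-3-enyl]-5-methoxynaphthalene-1,4-dione, via phenol silyl ether 22 (not isolated)
Conditions: K2CO3 (1.1 equiv), MeOH, 0 °C, argon; then 48% aq. HF (excess), MeCN, 0 °C → rt, polypropylene vessel
Reagents that add atoms: none
Why: Carbonate-mediated methanolysis (transesterification) removes the aryl acetate, which is activated by the peri quinone carbonyl, and aqueous HF then cleaves the secondary silyl ether under mildly acidic conditions that neither ionise the carbinol nor affect the alkene, so that the S centre is retained.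

Step 13
Reactants: 23 8-hydroxy-2-[(S)-1-hydroxy-4-methylpent-3-enyl]-5-methoxynaphthalene-1,4-dione; 24 3-methylbut-2-enoic acid
Product: 25 (S)-1-(8-hydroxy-5-methoxy-1,4-dioxo-1,4-dihydronaphthalen-2-yl)-4-methylpent-3-enyl 3-methylbut-2-enoate
Conditions: 24 (1.5 equiv), DCC (1.5 equiv), DMAP (0.2 equiv), CH2Cl2, 0 °C → rt
Reagents that add atoms: none
Why: Steglich esterification acylates the secondary side-chain hydroxyl in preference to the C8 phenol, whose nucleophilicity is damped by its strong hydrogen bond to the C1 carbonyl (the selectivity relied on in side-chain acylation of naphthazarin carbinols such as alkannin), and the C–O bond of the carbinol is not broken, so the configuration is kept.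

Compound list
1 | 4-bromo-2,5-dimethoxybenzaldehyde | COc1cc(C=O)c(OC)cc1Br | starting material
2 | 2-(4-bromo-2,5-dimethoxyphenyl)-1,3-dioxolane | COc1cc(C2OCCO2)c(OC)cc1Br | intermediate
3 | N,N-diethylcarbamoyl chloride | CCN(CC)C(=O)Cl | starting material
4 | [4-(1,3-dioxolan-2-yl)-2,5-dimethoxyphenyl]lithium | [Li]c1cc(OC)c(C2OCCO2)cc1OC | intermediate (not isolated)
5 | 4-(1,3-dioxolan-2-yl)-N,N-diethyl-2,5-dimethoxybenzamide | CCN(CC)C(=O)c1cc(OC)c(C2OCCO2)cc1OC | intermediate
6 | [2-(diethylcarbamoyl)-5-(1,3-dioxolan-2-yl)-3,6-dimethoxyphenyl]lithium | CCN(CC)C(=O)c1c([Li])c(OC)c(C2OCCO2)cc1OC | intermediate (not isolated)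
7 | 4-(1,3-dioxolan-2-yl)-N,N-diethyl-2-formyl-3,6-dimethoxybenzamide | CCN(CC)C(=O)c1c(C=O)c(OC)c(C2OCCO2)cc1OC | intermediate
8 | 4-(1,3-dioxolan-2-yl)-N,N-diethyl-2-(hydroxymethyl)-3,6-dimethoxybenzamide | CCN(CC)C(=O)c1c(CO)c(OC)c(C2OCCO2)cc1OC | intermediate (not isolated)
9 | 4,7-dimethoxy-1-oxo-1,3-dihydroisobenzofuran-5-carbaldehyde | COc1cc(C=O)c(OC)c2c1C(=O)OC2 | intermediate
10 | 5-[(S)-1-hydroxybut-3-enyl]-4,7-dimethoxyisobenzofuran-1(3H)-one | COc1cc([C@H](CC=C)O)c(OC)c2c1C(=O)OC2 | intermediate
11 | 5-[(S)-1-(tert-butyldimethylsilyloxy)but-3-enyl]-4,7-dimethoxyisobenzofuran-1(3H)-one | COc1cc([C@H](CC=C)O[Si](C)(C)C(C)(C)C)c(OC)c2c1C(=O)OC2 | intermediate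
12 | 5-[(S)-1-(tert-butyldimethylsilyloxy)-4-methylpent-3-enyl]-4,7-dimethoxyisobenzofuran-1(3H)-one | COc1cc([C@H](CC=C(C)C)O[Si](C)(C)C(C)(C)C)c(OC)c2c1C(=O)OC2 | intermediate
13 | 1,4,7-trimethoxy-5-[(S)-1-(tert-butyldimethylsilyloxy)-4-methylpent-3-enyl]-3H-isobenzofuran-2-ium tetrafluoroborate | COc1cc([C@H](CC=C(C)C)O[Si](C)(C)C(C)(C)C)c(OC)c2c1C(OC)=[O+]C2.F[B-](F)(F)F | intermediate (not isolated)
14 | 1,1,4,7-tetramethoxy-5-[(S)-1-(tert-butyldimethylsilyloxy)-4-methylpent-3-enyl]-1,3-dihydroisobenzofuran | COc1cc([C@H](CC=C(C)C)O[Si](C)(C)C(C)(C)C)c(OC)c2c1C(OC)(OC)OC2 | intermediate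
15 | phenyl vinyl sulfoxide | C=CS(=O)c1ccccc1 | starting material
16 | 1,4,7-trimethoxy-5-[(S)-1-(tert-butyldimethylsilyloxy)-4-methylpent-3-enyl]isobenzofuran | COC1=C2C(OC)=CC([C@H](CC=C(C)C)O[Si](C)(C)C(C)(C)C)=C(OC)C2=CO1 | intermediate (not isolated)
17 | 1,5,8-trimethoxy-2-(phenylsulfinyl)-6-[(S)-1-(tert-butyldimethylsilyloxy)-4-methylpent-3-enyl]-1,2,3,4-tetrahydro-1,4-epoxynaphthalene (isomer mixture, one regioisomer drawn, new centres unassigned) | COC12OC(CC1S(=O)c1ccccc1)c1c(OC)c([C@H](CC=C(C)C)O[Si](C)(C)C(C)(C)C)cc(OC)c21 | intermediate (not isolated)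
18 | 1,5,8-trimethoxy-6-[(S)-1-(tert-butyldimethylsilyloxy)-4-methylpent-3-enyl]-1,4-dihydro-1,4-epoxynaphthalene (bridgehead centres unassigned) | COC12OC(C=C1)c1c(OC)c([C@H](CC=C(C)C)O[Si](C)(C)C(C)(C)C)cc(OC)c21 | intermediate (not isolated)
19 | 7-[(S)-1-(tert-butyldimethylsilyloxy)-4-methylpent-3-enyl]-4,5,8-trimethoxynaphthalen-1-ol | COc1cc([C@H](CC=C(C)C)O[Si](C)(C)C(C)(C)C)c(OC)c2c(O)ccc(OC)c12 | intermediate
20 | 7-[(S)-1-(tert-butyldimethylsilyloxy)-4-methylpent-3-enyl]-4,5,8-trimethoxynaphthalen-1-yl acetate | COc1cc([C@H](CC=C(C)C)O[Si](C)(C)C(C)(C)C)c(OC)c2c(OC(C)=O)ccc(OC)c12 | intermediate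
21 | 7-[(S)-1-(tert-butyldimethylsilyloxy)-4-methylpent-3-enyl]-4-methoxy-5,8-dioxo-5,8-dihydronaphthalen-1-yl acetate | COc1ccc(OC(C)=O)c2c1C(=O)C=C([C@H](CC=C(C)C)O[Si](C)(C)C(C)(C)C)C2=O | intermediate
22 | 8-hydroxy-5-methoxy-2-[(S)-1-(tert-butyldimethylsilyloxy)-4-methylpent-3-enyl]naphthalene-1,4-dione | COc1ccc(O)c2c1C(=O)C=C([C@H](CC=C(C)C)O[Si](C)(C)C(C)(C)C)C2=O | intermediate (not isolated)
23 | 8-hydroxy-2-[(S)-1-hydroxy-4-methylpent-3-enyl]-5-methoxynaphthalene-1,4-dione | COc1ccc(O)c2c1C(=O)C=C([C@H](CC=C(C)C)O)C2=O | intermediate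
24 | 3-methylbut-2-enoic acid | CC(C)=CC(=O)O | starting material
25 | (S)-1-(8-hydroxy-5-methoxy-1,4-dioxo-1,4-dihydronaphthalen-2-yl)-4-methylpent-3-enyl 3-methylbut-2-enoate | COc1ccc(O)c2c1C(=O)C=C([C@H](CC=C(C)C)OC(=O)C=C(C)C)C2=O | target

Total step count: 13. Longest linear sequence: 13 steps (1 → 25).

Steps most likely to fail

Step 9. The bridged adduct may aromatise by loss of water instead of loss of sulfenic acid, which would keep sulfur on ring A. The sulfenic acid set free may also sulfenylate the electron-rich naphthol as it forms. The fallback sets out from 14 and returns at 19. The same isobenzofuran 16 is generated (pivalic acid cat., toluene, 80 °C) in the presence of ethynyl p-tolyl sulfone, an alkyne dienophile that needs no elimination. The cycloadduct 1,5,8-trimethoxy-2-(4-methylphenylsulfonyl)-6-[(S)-1-(tert-butyldimethylsilyloxy)-4-methylpent-3-enyl]-1,4-dihydro-1,4-epoxynaphthalene F1 is already at the naphthalene oxidation level. Its ketal bridge should open in the same flask to 7-[(S)-1-(tert-butyldimethylsilyloxy)-4-methylpent-3-enyl]-4,5,8-trimethoxy-3-(4-methylphenylsulfonyl)naphthalen-1-ol F2. Reductive desulfonylation (sodium amalgam, Na2HPO4, MeOH/THF, −20 °C → rt) then gives 19.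

Step 8. O-Methylation of the hindered, conjugated lactone may be too slow, and acid released from the oxonium salt over the long reaction time may cleave the silyl ether or protonate the alkene. The fallback sets out from 12 and returns at 14, activating the lactone through sulfur instead. Thionation with Lawesson's reagent (toluene, 110 °C) should give 5-[(S)-1-(tert-butyldimethylsilyloxy)-4-methylpent-3-enyl]-4,7-dimethoxyisobenzofuran-1(3H)-thione F3. Its nucleophilic sulfur is methylated quickly by MeOTf (CH2Cl2, 0 °C) to 4,7-dimethoxy-1-(methylsulfanyl)-5-[(S)-1-(tert-butyldimethylsilyloxy)-4-methylpent-3-enyl]-3H-isobenzofuran-2-ium trifluoromethanesulfonate F4. NaOMe/MeOH at −78 °C adds to give 1,4,7-trimethoxy-1-(methylsulfanyl)-5-[(S)-1-(tert-butyldimethylsilyloxy)-4-methylpent-3-enyl]-1,3-dihydroisobenzofuran F5. Thiophilic exchange (AgOTf, MeOH, 2,6-lutidine, 0 °C) replaces the methylsulfanyl group by methoxy to give 14.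

Step 13. The acylation may fail to discriminate between the carbinol and the chelated phenol, or may stall on the hindered carbinol next to the quinone with rearrangement of the activated acid to the N-acylurea. The fallback sets out from 21 and returns at 25, acylating while the phenol is still masked. Desilylation alone (HF·pyridine, THF, 0 °C) gives 7-[(S)-1-hydroxy-4-methylpent-3-enyl]-4-methoxy-5,8-dioxo-5,8-dihydronaphthalen-1-yl acetate F6. Acylation with 3-methylbut-2-enoyl chloride (pyridine, DMAP cat., CH2Cl2, −20 °C) gives (S)-1-(8-acetoxy-5-methoxy-1,4-dioxo-1,4-dihydronaphthalen-2-yl)-4-methylpent-3-enyl 3-methylbut-2-enoate F7. The activated aryl acetate is then cleaved in preference to the hindered conjugated alkyl ester (K2CO3, MeOH, −10 °C, short contact) to give 25.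

Further compounds
F1 | step 9 | 1,5,8-trimethoxy-2-(4-methylphenylsulfonyl)-6-[(S)-1-(tert-butyldimethylsilyloxy)-4-methylpent-3-enyl]-1,4-dihydro-1,4-epoxynaphthalene | COC12OC(C=C1S(=O)(=O)c1ccc(C)cc1)c1c(OC)c([C@H](CC=C(C)C)O[Si](C)(C)C(C)(C)C)cc(OC)c21
F2 | step 9 | 7-[(S)-1-(tert-butyldimethylsilyloxy)-4-methylpent-3-enyl]-4,5,8-trimethoxy-3-(4-methylphenylsulfonyl)naphthalen-1-ol | COc1cc([C@H](CC=C(C)C)O[Si](C)(C)C(C)(C)C)c(OC)c2c(O)cc(S(=O)(=O)c3ccc(C)cc3)c(OC)c12
F3 | step 8 | 5-[(S)-1-(tert-butyldimethylsilyloxy)-4-methylpent-3-enyl]-4,7-dimethoxyisobenzofuran-1(3H)-thione | COc1cc([C@H](CC=C(C)C)O[Si](C)(C)C(C)(C)C)c(OC)c2c1C(=S)OC2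
F4 | step 8 | 4,7-dimethoxy-1-(methylsulfanyl)-5-[(S)-1-(tert-butyldimethylsilyloxy)-4-methylpent-3-enyl]-3H-isobenzofuran-2-ium trifluoromethanesulfonate | COc1cc([C@H](CC=C(C)C)O[Si](C)(C)C(C)(C)C)c(OC)c2c1C(SC)=[O+]C2.[O-]S(=O)(=O)C(F)(F)F
F5 | step 8 | 1,4,7-trimethoxy-1-(methylsulfanyl)-5-[(S)-1-(tert-butyldimethylsilyloxy)-4-methylpent-3-enyl]-1,3-dihydroisobenzofuran | COc1cc([C@H](CC=C(C)C)O[Si](C)(C)C(C)(C)C)c(OC)c2c1C(OC)(SC)OC2
F6 | step 13 | 7-[(S)-1-hydroxy-4-methylpent-3-enyl]-4-methoxy-5,8-dioxo-5,8-dihydronaphthalen-1-yl acetate | COc1ccc(OC(C)=O)c2c1C(=O)C=C([C@H](CC=C(C)C)O)C2=O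
F7 | step 13 | (S)-1-(8-acetoxy-5-methoxy-1,4-dioxo-1,4-dihydronaphthalen-2-yl)-4-methylpent-3-enyl 3-methylbut-2-enoate | COc1ccc(OC(C)=O)c2c1C(=O)C=C([C@H](CC=C(C)C)OC(=O)C=C(C)C)C2=O
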